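Ring A is built last, onto a monocyclic 4-pyranone that already carries ring C and the trimethoxyphenyl ring B. Because C7 and C8 of ring A are unsubstituted and C5 and C6 bear only oxygen, the C6–C7 pair is traced back to methyl 2-methoxyacrylate, stitched between an ester carbon attached to C4a (it becomes C5) and a methyl carbon attached to C8a (it becomes C8). One Michael–Dieckmann operation forms C7–C8 and C5–C6, closes ring A as a cyclohexanone and places both ring A oxygens. The precursor is methyl 2-methyl-4-oxo-6-(3,4,5-trimethoxyphenyl)-4H-pyran-3-carboxylate; decarboxylation, dehydrogenation and O-methylation then complete the target.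

Key step: step 3

Remark: the target has no stereocentre. The one stereocentre that arises on the way (C6 of 10 and 11) is carried as a racemate and disappears in step 5. Ring positions of the bicyclic compounds follow flavone numbering (O1, C2 to C4, C4a, C5 to C8, C8a).

Step 1
Reactants: 1 5-iodo-1,2,3-trimethoxybenzene; 2 propiolic acid
Product: 3 3-(3,4,5-trimethoxyphenyl)prop-2-ynoic acid
Conditions: Pd(PPh3)4 (5 mol %), DBU (2.4 equiv), DMSO, 35 °C; then 1 M HCl
Reagents that add atoms: none
Why: Copper-free Sonogashira coupling of an aryl iodide with the DBU salt of propiolic acid is an established entry to arylpropiolic acids, and at 35 °C the carboxylate should be retained because decarboxylation needs a higher temperature.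

Step 2
Reactants: 3 3-(3,4,5-trimethoxyphenyl)prop-2-ynoic acid; 4 methyl acetoacetate
Product: 7 methyl 2-methyl-4-oxo-6-(3,4,5-trimethoxyphenyl)-4H-pyran-3-carboxylate, via acid chloride 5 (not isolated), via ynone tricarbonyl 6 (not isolated)
Conditions: (COCl)2 (1.2 equiv), DMF (cat.), CH2Cl2, 0 °C to rt, evaporate; then 4 (1.1 equiv), MgCl2 (1.1 equiv), pyridine (2.2 equiv), CH2Cl2, 0 °C to rt; 1 M HCl wash; Et3N (0.2 equiv), CH2Cl2, rt
Reagents that add atoms: none
Why: Oxalyl chloride converts 3 into acid chloride 5, the magnesium chelate of 4 formed by soft enolisation is C-acylated to tricarbonyl 6, and the enol oxygen of its acetyl group then adds 6-endo-dig to the electrophilic β-carbon of the ynone (intramolecular oxa-Michael addition) to give the 4-pyranone.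

Step 3
Reactants: 7 methyl 2-methyl-4-oxo-6-(3,4,5-trimethoxyphenyl)-4H-pyran-3-carboxylate; 8 methyl 2-methoxyacrylate
Product: 10 racemic methyl 6-methoxy-4,5-dioxo-2-(3,4,5-trimethoxyphenyl)-5,6,7,8-tetrahydro-4H-chromene-6-carboxylate, via Michael adduct diester 9 (not isolated)
Conditions: LiN(iPr)2 (1.1 equiv), THF, −78 °C; 8 (1.2 equiv), −78 °C; LiN(SiMe3)2 (1.1 equiv), −78 to 0 °C; then AcOH
Reagents that add atoms: none
Why: Proposed new method: LiN(iPr)2 removes a proton from the C2 methyl group of 7 (pyranone numbering), which is acidified vinylogously by the C4 ketone and the C3 ester, and the delocalised dienolate adds through its CH2 terminus to the β-carbon of 8 (bond C7–C8, flavone numbering), giving the α-methoxy ester enolate of 9. On warming, this enolate attacks the lithium-chelated ring ester in a 6-exo-trig Dieckmann closure (bond C5–C6, ring A) with loss of methoxide. The closest known reaction type is the Staunton–Weinreb annulation (Michael–Dieckmann reaction of a laterally lithiated ortho-toluate with an unsaturated ester), and lateral lithiation of 2-methyl-4-pyranones is established, so only the pairing of this donor with the annulation is untested. The C6 stereocentre has no controlling element and should form as a racemate, which is acceptable because C6 becomes sp2 in step 5. The selectivity needed is regiochemical and is secured by connectivity, since the methyl carbon can bond only to the acrylate β-carbon and the methoxy-bearing carbon only to the ester carbon, which places the methoxyl at C6 next to the C5 ketone; reaction of the dienolate at its CH2 end is favoured because only that mode restores the pyranone. As 10 has no proton between its carbonyl groups, LiN(SiMe3)2 is added to convert it into a dienolate by deprotonation at C8, which should shield the C5 ketone from retro-Claisen attack by methoxide.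

Step 4
Reactants: 10 racemic methyl 6-methoxy-4,5-dioxo-2-(3,4,5-trimethoxyphenyl)-5,6,7,8-tetrahydro-4H-chromene-6-carboxylate
Product: 11 racemic 6-methoxy-2-(3,4,5-trimethoxyphenyl)-7,8-dihydro-4H-chromene-4,5(6H)-dione
Conditions: LiCl (3 equiv), H2O (2 equiv), DMSO, 140 °C
Reagents that add atoms: none
Why: Krapcho dealkoxycarbonylation, in which chloride attacks the ester methyl group in an SN2 reaction, the β-keto carboxylate loses CO2 and water protonates the enolate to leave C6 as a racemic CH(OMe) centre, while the aryl methyl ethers should resist chloride at this temperature.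

Step 5
Reactants: 11 racemic 6-methoxy-2-(3,4,5-trimethoxyphenyl)-7,8-dihydro-4H-chromene-4,5(6H)-dione
Product: 12 5-hydroxy-6-methoxy-2-(3,4,5-trimethoxyphenyl)-4H-chromen-4-one
Conditions: DDQ (1.2 equiv), 1,4-dioxane, 100 °C
Reagents that add atoms: none
Why: DDQ dehydrogenation of the cyclohexenone-type ring, in which hydride abstraction from the enol of the C5 ketone and proton loss remove H2 from ring A and tautomerisation to the hydrogen-bonded 5-hydroxyflavone supplies the driving force and erases the C6 stereocentre.

Step 6
Reactants: 12 5-hydroxy-6-methoxy-2-(3,4,5-trimethoxyphenyl)-4H-chromen-4-one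
Product: 13 5,6-dimethoxy-2-(3,4,5-trimethoxyphenyl)-4H-chromen-4-one (cerosilin B)
Conditions: MeI (3 equiv), K2CO3 (3 equiv), DMF, 50 °C
Reagents that add atoms: iodomethane, CI
Why: Williamson O-methylation of the phenoxide, in which the chelated 5-hydroxyl is the only acidic site, so warming with excess iodomethane in DMF should overcome the hydrogen bond to the C4 carbonyl.

Compound list
1 | 5-iodo-1,2,3-trimethoxybenzene | COc1cc(I)cc(OC)c1OC | starting material
2 | propiolic acid | C#CC(=O)O | starting material
3 | 3-(3,4,5-trimethoxyphenyl)prop-2-ynoic acid | COc1cc(C#CC(=O)O)cc(OC)c1OC | intermediate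
4 | methyl acetoacetate | COC(=O)CC(C)=O | starting material
5 | 3-(3,4,5-trimethoxyphenyl)prop-2-ynoyl chloride | COc1cc(C#CC(=O)Cl)cc(OC)c1OC | intermediate (not isolated)
6 | methyl 2-acetyl-3-oxo-5-(3,4,5-trimethoxyphenyl)pent-4-ynoate (enolised, configurationally labile) | COC(=O)C(C(C)=O)C(=O)C#Cc1cc(OC)c(OC)c(OC)c1 | intermediate (not isolated)
7 | methyl 2-methyl-4-oxo-6-(3,4,5-trimethoxyphenyl)-4H-pyran-3-carboxylate | COC(=O)c1c(C)oc(-c2cc(OC)c(OC)c(OC)c2)cc1=O | intermediate
8 | methyl 2-methoxyacrylate | C=C(OC)C(=O)OC | starting material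
9 | methyl 2-(3,4-dimethoxy-4-oxobutyl)-4-oxo-6-(3,4,5-trimethoxyphenyl)-4H-pyran-3-carboxylate (racemic; present in the flask as its lithium ester enolate) | COC(=O)C(OC)CCc1oc(-c2cc(OC)c(OC)c(OC)c2)cc(=O)c1C(=O)OC | intermediate (not isolated)
10 | methyl 6-methoxy-4,5-dioxo-2-(3,4,5-trimethoxyphenyl)-5,6,7,8-tetrahydro-4H-chromene-6-carboxylate (racemic) | COC(=O)C1(OC)CCc2oc(-c3cc(OC)c(OC)c(OC)c3)cc(=O)c2C1=O | intermediate
11 | 6-methoxy-2-(3,4,5-trimethoxyphenyl)-7,8-dihydro-4H-chromene-4,5(6H)-dione (racemic) | COC1CCc2oc(-c3cc(OC)c(OC)c(OC)c3)cc(=O)c2C1=O | intermediate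
12 | 5-hydroxy-6-methoxy-2-(3,4,5-trimethoxyphenyl)-4H-chromen-4-one | COc1ccc2oc(-c3cc(OC)c(OC)c(OC)c3)cc(=O)c2c1O | intermediate
13 | 5,6-dimethoxy-2-(3,4,5-trimethoxyphenyl)-4H-chromen-4-one (cerosilin B, achiral) | COc1cc(-c2cc(=O)c3c(OC)c(OC)ccc3o2)cc(OC)c1OC | target

Total step count: 6
Longest linear sequence: 6 steps (1 → 3 → 7 → 10 → 11 → 12 → 13)

Steps most likely to fail

1. Step 3 (Proposed new method). Several processes could divert the annulation:
- anionic oligomerisation of the acrylate;
- proton transfer from the acidic pyranone CH2 that quenches the ester enolate before ring closure;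
- retro-Claisen opening of the ring by methoxide;
- nucleophilic opening of the pyranone.

The fallback uses only known aryl ynone chemistry; it sets out from 3 and comes back to the route at 13, replacing steps 2 to 6.
- Acid 3 is converted through acid chloride 5 (as in step 2) with MeNHOMe·HCl and pyridine into the Weinreb amide N-methoxy-N-methyl-3-(3,4,5-trimethoxyphenyl)prop-2-ynamide F1.
- Commercial 3,4-dimethoxyphenol is protected with MOMCl and iPr2NEt as 1,2-dimethoxy-4-(methoxymethoxy)benzene F2.
- n-BuLi in THF at 0 °C should lithiate F2 at the position flanked by the OMOM and OMe groups (cooperative directed ortho-metalation) to give [2,3-dimethoxy-6-(methoxymethoxy)phenyl]lithium F3.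
- Addition of F3 to F1 at −78 °C should give the ynone 1-[2,3-dimethoxy-6-(methoxymethoxy)phenyl]-3-(3,4,5-trimethoxyphenyl)prop-2-yn-1-one F4.
- HCl in MeOH should remove the MOM group to give the phenol 1-(6-hydroxy-2,3-dimethoxyphenyl)-3-(3,4,5-trimethoxyphenyl)prop-2-yn-1-one F5.
- K2CO3 in acetone should then close the pyranone by 6-endo-dig oxa-Michael addition and give 13 directly.

2. Step 2. The enolate may be acylated on oxygen, it may add in conjugate fashion to the ynoyl chloride, or the ring may close through the wrong oxygen or in the 5-exo sense.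

The fallback avoids the alkyne altogether; it sets out from 4 and comes back at 7.
- Methyl acetoacetate 4 is condensed with pyrrolidine (toluene, Dean–Stark) to the enamine methyl (E)-3-(pyrrolidin-1-yl)but-2-enoate F6.
- Separately, commercial 3,4,5-trimethoxybenzoyl chloride and Meldrum's acid (pyridine, CH2Cl2) should give 5-[hydroxy(3,4,5-trimethoxyphenyl)methylidene]-2,2-dimethyl-1,3-dioxane-4,6-dione F7.
- Heating F7 with acetone in toluene should give the dioxinone 2,2-dimethyl-6-(3,4,5-trimethoxyphenyl)-4H-1,3-dioxin-4-one F8.
- Thermolysis of F8 in toluene at 110 °C in the presence of F6 should release the aroylketene 3-oxo-3-(3,4,5-trimethoxyphenyl)prop-1-en-1-one F9, which acylates the enamine carbon.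
- Closure of the aroyl enol oxygen onto the iminium carbon and loss of pyrrolidine should give 7. This is the known formation of 4-pyranones from acylketenes and enamines.

3. Step 5. Hydride abstraction from an electron-poor, cross-conjugated enol may be slow or incomplete, and prolonged heating with the quinone may oxidise the electron-rich aryl ring.

The fallback replaces the quinone by a palladium-mediated sequence; it sets out from 11 and comes back at 12.
- Ketone 11 is deprotonated with LiN(SiMe3)2 at −78 °C and silylated with Me3SiCl to the silyl enol ether 6-methoxy-2-(3,4,5-trimethoxyphenyl)-5-(trimethylsilyloxy)-7,8-dihydro-4H-chromen-4-one F10.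
- Pd(OAc)2 in MeCN (Saegusa–Ito oxidation) should introduce the ring A double bond by palladation and β-hydride elimination, and tautomerisation should give 12.
- The regioisomeric dienol ether from deprotonation at C8 would converge on the same phenol.

Further compounds
F1 | step 3 | N-methoxy-N-methyl-3-(3,4,5-trimethoxyphenyl)prop-2-ynamide | COc1cc(C#CC(=O)N(C)OC)cc(OC)c1OC
F2 | step 3 | 1,2-dimethoxy-4-(methoxymethoxy)benzene | COCOc1ccc(OC)c(OC)c1
F3 | step 3 | [2,3-dimethoxy-6-(methoxymethoxy)phenyl]lithium | [Li]c1c(OCOC)ccc(OC)c1OC
F4 | step 3 | 1-[2,3-dimethoxy-6-(methoxymethoxy)phenyl]-3-(3,4,5-trimethoxyphenyl)prop-2-yn-1-one | COCOc1ccc(OC)c(OC)c1C(=O)C#Cc1cc(OC)c(OC)c(OC)c1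
F5 | step 3 | 1-(6-hydroxy-2,3-dimethoxyphenyl)-3-(3,4,5-trimethoxyphenyl)prop-2-yn-1-one | COc1ccc(O)c(C(=O)C#Cc2cc(OC)c(OC)c(OC)c2)c1OC
F6 | step 2 | methyl (E)-3-(pyrrolidin-1-yl)but-2-enoate | COC(=O)/C=C(\C)N1CCCC1
F7 | step 2 | 5-[hydroxy(3,4,5-trimethoxyphenyl)methylidene]-2,2-dimethyl-1,3-dioxane-4,6-dione | COc1cc(C(O)=C2C(=O)OC(C)(C)OC2=O)cc(OC)c1OC
F8 | step 2 | 2,2-dimethyl-6-(3,4,5-trimethoxyphenyl)-4H-1,3-dioxin-4-one | COc1cc(C2=CC(=O)OC(C)(C)O2)cc(OC)c1OC
F9 | step 2 | 3-oxo-3-(3,4,5-trimethoxyphenyl)prop-1-en-1-one | COc1cc(C(=O)C=C=O)cc(OC)c1OC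
F10 | step 5 | 6-methoxy-2-(3,4,5-trimethoxyphenyl)-5-(trimethylsilyloxy)-7,8-dihydro-4H-chromen-4-one | COC1=C(O[Si](C)(C)C)c2c(oc(-c3cc(OC)c(OC)c(OC)c3)cc2=O)CC1
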